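Start from the leftover L, the part of the charge not yet product. First order means that L shrinks by the same factor in equal times, at any charge. The west run (0.67 mM) and the east run (1.5 mM) read alike, 46.7% and 46.9% at 90.0 s, with a scatter of 0.5 percentage points. So you carry their curve over to the flask at 1.0 mM.

| flask | substrate | remark | time |
|---|---|---|---|
| west | 0.67 mM | run made earlier |  |
| east | 1.5 mM | run made earlier |  |
| flask | 1.0 mM |  | 2.5 min |

- west (time / s: product / %): 40.0: 17.0; 50.0: 23.7; 60.0: 30.7; 80.0: 41.3; 90.0: 46.7
- east (time / s: product / %): 40.0: 16.8; 50.0: 22.9; 60.0: 30.0; 80.0: 41.1; 90.0: 46.9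

(each reading ± 0.5 percentage points)

- time up to 2.5 min at which product stands highest
- the amount of product, in percent of the substrate charged, at that time

- the analysis behind the earlier runs scatters by 0.5 percentage points, standard deviation

First round: assume no delay, so L = exp(−kt). West's last reading gives k = 0.00699 s⁻¹. Put that back into west's first reading:

product at 40.0 s = 24.4%, read 17.0%

That is higher than the reading, so product starts late.

Second round: L = exp(−k(t − τ)), with τ the lag. Between two readings τ cancels:

k = ln(L first / L last) / (time between) = 0.00886 s⁻¹ west, 0.00898 s⁻¹ east

Their mean, 0.00892 s⁻¹, is the leftover clock, the rate constant at which the leftover falls after the lag. The first readings then give τ = 19.2 s.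

Test it on readings not used: at 60.0 s the law gives 30.5%, and the runs read 30.7% and 30.0%.

In this law L falls throughout, so my time is the end of the window, 2.5 min:

product = 1 − L = 68.8%

The forecast says 71% at 2.5 min, higher than my figure. Its ground for the time: “there is no sign that product is being consumed”.

The flask gives 70.2% at 2.50 min.

    intermediate C → product (k = 0.360 s⁻¹)
    intermediate A → intermediate B (k = 0.200 s⁻¹)
    intermediate B → intermediate C (k = 0.0100 s⁻¹)
    substrate ⇌ dormant form (K = 3.10, k = 0.370 s⁻¹)
    substrate → intermediate A (k = 0.230 s⁻¹)

In the flask at that time nearly all of the leftover is intermediate B, 28.7%, the resting state. At 1.25 min the clock gives 39.2%, and the flask stood at 38.4%. For the same flask left until 10 min, the clock gives 99.4%, and that flask reached 99.7%.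

The runs are simulated from invented constants; scatter was added.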